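**Plan**
1. Labdane numbering is used: C4 carries CH3/CO2H, C5 and C10 are the ring-fusion carbons, C8=C9 is the ring alkene, C11–C15 the side chain. Retrosynthesis: the acetate and the C19 acid are unmasked last; C9–C11 is cut (enol triflate + alkylborane); the C4 methyl is cut (enolate methylation); then C7–C8 and C5–C10 are cut together, which opens both rings to an acyclic keto enal.
2. Enabling feature: the tetrasubstituted ring-B alkene C8=C9 is a masked C9 ketone whose two α-carbons are C8 (methyl-bearing) and the quaternary C10, and C5–C6–C7 is a three-carbon enal. Ring B is therefore a ketone-plus-enal [3+3] Michael/aldol-condensation product, and the Michael bond is also the last bond of ring A.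
3. Forward: pentan-3-one is alkylated (C1–C3), then joined to dimethyl malonate (C4) and propynal (C5–C7). One acid-catalysed cascade closes ring A (C5–C10) and then ring B (C7–C8) to a trans-fused enone.
4. Reductive triflation gives the C8=C9 enol triflate; B-alkyl Suzuki coupling attaches C11–C15; C4 methylation, desilylation, ester cleavage and acetylation finish.
5. Stereochemistry: C5 and C10 come from the chiral phosphoric acid and a chair transition state in the cascade; C4 from equatorial methylation anti to the C10 methyl; the 13E alkene is bought in (E)-3-methylpent-2-en-4-yn-1-ol.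

Key step: step 4

Assumption: propynal is taken as a purchasable reagent; the sense of induction of the phosphoric acid in step 4 cannot be assigned in advance, so the TRIP enantiomer that favours the (4aS,8aR)-enone is chosen by trial.

**Step 1**
Reactants: 1 pentan-3-one; 2 1-chloro-3-iodopropane
Product: 4 racemic 7-chloro-4-methylheptan-3-one, via lithium enolate 3 (not isolated)
Conditions: LiN(i-Pr)2 (LDA), THF, −78 °C; then 2, DMPU, −78 → 0 °C
Reagents that add atoms: none
Why: Lithium enolate alkylation of a symmetrical ketone, in which the enolate attacks the iodide terminus of 2 because iodide is by far the better leaving group; the new stereocentre is racemic by design, since it is erased by enolisation in step 4.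

**Step 2**
Reactants: 4 racemic 7-chloro-4-methylheptan-3-one; 5 dimethyl malonate
Product: 7 dimethyl 2-(4-methyl-5-oxoheptyl)propanedioate, via sodium dimethyl malonate 6 (not isolated)
Conditions: NaH, 5 (1.5 equiv), DMF, 0 °C; then 4, NaI (10 mol %), 60 °C
Reagents that add atoms: none
Why: Malonic ester alkylation (SN2, assisted by in situ Finkelstein exchange), in which the weakly basic malonate anion should not enolise the ketone, so intramolecular ketone alkylation is not expected to compete.

**Step 3**
Reactants: 7 dimethyl 2-(4-methyl-5-oxoheptyl)propanedioate; 8 propynal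
Product: 9 dimethyl 2-(4-methyl-5-oxoheptyl)-2-[(E)-3-oxoprop-1-enyl]propanedioate
Conditions: 8 (1.3 equiv), Cs2CO3 (10 mol %), MeCN, −20 → 0 °C; then DABCO (5 mol %), rt
Reagents that add atoms: none
Why: Base-catalysed Michael addition of a 2-alkylmalonate to an ynal should give the γ-quaternary enal, and reversible amine addition should equilibrate it to the E isomer; no stereocentre is formed.

**Step 4**
Reactants: 9 dimethyl 2-(4-methyl-5-oxoheptyl)-2-[(E)-3-oxoprop-1-enyl]propanedioate
Product: 12 dimethyl (4aS,8aR)-4a,6-dimethyl-5-oxo-3,4,4a,5,8,8a-hexahydronaphthalene-1,1(2H)-dicarboxylate, via keto aldehyde 10 (not isolated), via ketol 11 (not isolated)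
Conditions: TRIP [3,3′-bis(2,4,6-triisopropylphenyl)-1,1′-binaphthyl-2,2′-diyl hydrogen phosphate] (10 mol %, enantiomer chosen for the configuration of 12), toluene (0.05 M), 60 °C; then TsOH·H2O (10 mol %), 80 °C
Reagents that add atoms: none
Why: Proposed new method: the phosphoric acid tautomerises the ketone to its more substituted C9=C10 enol and, hydrogen-bonded to both the enol O–H and the formyl oxygen, delivers enol carbon C10 to C5 of the E-enal in a 6-(enolexo)-exo-trig conjugate addition that closes ring A (C5–C10). The 1,5-keto aldehyde 10 is then enolised towards C8 and closes ring B by a 6-(enolendo)-exo-trig aldol addition to the C7 aldehyde (C7–C8), and acid-promoted dehydration of ketol 11 gives the conjugated enone 12. The closest known reaction types are the chiral-phosphoric-acid "enol catalysis" Michael addition of α-branched cyclic ketones to enones, which gives α-quaternary ketones, and the Robinson-type Michael/aldol condensation; the new element is the intramolecular use on an acyclic ketone with an enal, run as a [3+3] union of the two α-carbons of one ketone with a three-carbon enal. C5 is set by the catalyst, whose aryl groups shield one enantiotopic face of the enal β-carbon in the doubly hydrogen-bonded transition state, and C10 is set relative to C5 by a chair-like transition state for ring A in which the catalyst-bound enol carbon C9 and the enal carbon C6 are both equatorial and the C10 methyl is axial, which is the trans ring fusion. The step needs enolisation towards C10 rather than C8 and Michael addition before aldol addition, both secured by ring size (the C8 enol could reach C5 only through an eight-membered ring and C7 only through a ten-membered ring while ring A is open), and it needs an enal that cannot deconjugate, secured by the quaternary malonate carbon C4, which also favours closure (Thorpe–Ingold effect). The racemic α-stereocentre of 9 is erased in the achiral enol, so both enantiomers of 9 should converge on one product.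

**Step 5**
Reactants: 12 dimethyl (4aS,8aR)-4a,6-dimethyl-5-oxo-3,4,4a,5,8,8a-hexahydronaphthalene-1,1(2H)-dicarboxylate
Product: 13 methyl (4aS,8aS)-4a,6-dimethyl-5-oxo-1,2,3,4,4a,5,8,8a-octahydronaphthalene-1-carboxylate (C-1 epimers; ring fusion unchanged)
Conditions: LiCl, H2O (2 equiv), DMSO, 160 °C
Reagents that add atoms: none
Why: Krapcho dealkoxycarbonylation of the geminal diester (chloride SN2 at an O-methyl group, then decarboxylation) under near-neutral conditions that the enone should tolerate; the C4 centre formed as a mixture is reset in step 10.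

**Step 6**
Reactants: 13 methyl (4aS,8aS)-4a,6-dimethyl-5-oxo-1,2,3,4,4a,5,8,8a-octahydronaphthalene-1-carboxylate
Product: 15 methyl (4aS,8aS)-4a,6-dimethyl-5-(trifluoromethanesulfonyloxy)-1,2,3,4,4a,7,8,8a-octahydronaphthalene-1-carboxylate (C-1 epimers), via lithium enolate 14 (not isolated)
Conditions: LiBH(s-Bu)3 (L-Selectride), THF, −78 °C; then PhNTf2, −78 → 0 °C
Reagents that add atoms: N-phenylbis(trifluoromethanesulfonimide), O=S(=O)(N(c1ccccc1)S(=O)(=O)C(F)(F)F)C(F)(F)F
Why: Reductive triflation, in which conjugate hydride addition to the β-unsubstituted enone gives the C8=C9 enolate regiospecifically (C10 is quaternary) and O-sulfonylation fixes the tetrasubstituted ring alkene as its enol triflate.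

**Step 7**
Reactants: 16 (E)-3-methylpent-2-en-4-yn-1-ol
Product: 17 tert-butyldimethyl{[(E)-3-methylpent-2-en-4-yn-1-yl]oxy}silane
Conditions: TBSCl, imidazole, DMF, rt
Reagents that add atoms: tert-butyldimethylsilyl chloride, CC(C)(C)[Si](C)(C)Cl
Why: Standard silylation of a primary allylic alcohol, which leaves the alkene geometry untouched.

**Step 8**
Reactants: 17 tert-butyldimethyl{[(E)-3-methylpent-2-en-4-yn-1-yl]oxy}silane
Product: 18 tert-butyldimethyl{[(E)-3-methylpenta-2,4-dien-1-yl]oxy}silane
Conditions: H2 (1 atm), Pd/CaCO3 poisoned with Pb(OAc)2 (Lindlar catalyst), quinoline, hexane, rt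
Reagents that add atoms: none
Why: Lindlar semihydrogenation of the terminal alkyne should stop at the 1,3-diene and leave the E trisubstituted alkene unchanged.

**Step 9**
Reactants: 18 tert-butyldimethyl{[(E)-3-methylpenta-2,4-dien-1-yl]oxy}silane; 15 methyl (4aS,8aS)-4a,6-dimethyl-5-(trifluoromethanesulfonyloxy)-1,2,3,4,4a,7,8,8a-octahydronaphthalene-1-carboxylate
Product: 20 methyl (4aS,8aS)-5-[(E)-5-(tert-butyldimethylsilyloxy)-3-methylpent-3-enyl]-4a,6-dimethyl-1,2,3,4,4a,7,8,8a-octahydronaphthalene-1-carboxylate (C-1 epimers), via alkylborane 19 (not isolated)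
Conditions: 9-BBN, THF, 0 °C → rt; then 15, PdCl2(dppf) (5 mol %), AsPh3 (10 mol %), Cs2CO3, DMF/THF/H2O, rt → 50 °C
Reagents that add atoms: none
Why: 9-BBN should hydroborate only the monosubstituted terminal alkene of the diene at its terminal carbon, and B-alkyl Suzuki–Miyaura coupling of the primary alkylborane with the enol triflate (a 2,6,6-trisubstituted cyclohexenyl triflate, an established coupling partner type) forms C9–C11 with the ring-alkene position and the E geometry retained.

**Step 10**
Reactants: 20 methyl (4aS,8aS)-5-[(E)-5-(tert-butyldimethylsilyloxy)-3-methylpent-3-enyl]-4a,6-dimethyl-1,2,3,4,4a,7,8,8a-octahydronaphthalene-1-carboxylate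
Product: 22 methyl (1S,4aS,8aR)-5-[(E)-5-(tert-butyldimethylsilyloxy)-3-methylpent-3-enyl]-1,4a,6-trimethyl-1,2,3,4,4a,7,8,8a-octahydronaphthalene-1-carboxylate, via lithium ester enolate 21 (not isolated)
Conditions: LiN(i-Pr)2 (LDA), THF, −78 °C; then MeI, DMPU, −78 → −20 °C
Reagents that add atoms: iodomethane, CI
Why: Alkylation of the exocyclic ester enolate, in which iodomethane should approach from the equatorial α-face because the axial β-face is blocked by the syn-axial C10 methyl, so the new methyl is equatorial and the ester axial, which sets C4 as S.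

**Step 11**
Reactants: 22 methyl (1S,4aS,8aR)-5-[(E)-5-(tert-butyldimethylsilyloxy)-3-methylpent-3-enyl]-1,4a,6-trimethyl-1,2,3,4,4a,7,8,8a-octahydronaphthalene-1-carboxylate
Product: 23 methyl (1S,4aS,8aR)-5-[(E)-5-hydroxy-3-methylpent-3-enyl]-1,4a,6-trimethyl-1,2,3,4,4a,7,8,8a-octahydronaphthalene-1-carboxylate
Conditions: Bu4NF, THF, 0 °C → rt
Reagents that add atoms: none
Why: Fluoride cleavage of the silyl ether, which touches neither the alkenes nor the hindered ester.

**Step 12**
Reactants: 23 methyl (1S,4aS,8aR)-5-[(E)-5-hydroxy-3-methylpent-3-enyl]-1,4a,6-trimethyl-1,2,3,4,4a,7,8,8a-octahydronaphthalene-1-carboxylate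
Product: 24 (1S,4aS,8aR)-5-[(E)-5-hydroxy-3-methylpent-3-enyl]-1,4a,6-trimethyl-1,2,3,4,4a,7,8,8a-octahydronaphthalene-1-carboxylic acid
Conditions: NaSEt, DMF, 100 °C; then aq. HCl to pH 3
Reagents that add atoms: none
Why: SN2 demethylation of the hindered axial methyl ester by thiolate at the O-methyl carbon, so that shielding of the acyl carbon by the syn-axial methyl does not matter and no stereocentre is touched.

**Step 13**
Reactants: 24 (1S,4aS,8aR)-5-[(E)-5-hydroxy-3-methylpent-3-enyl]-1,4a,6-trimethyl-1,2,3,4,4a,7,8,8a-octahydronaphthalene-1-carboxylic acid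
Product: 25 (1S,4aS,8aR)-5-[(E)-5-acetoxy-3-methylpent-3-enyl]-1,4a,6-trimethyl-1,2,3,4,4a,7,8,8a-octahydronaphthalene-1-carboxylic acid (15-acetoxylabda-8,13E-dien-19-oic acid)
Conditions: Ac2O, pyridine, CH2Cl2, 0 °C → rt; aqueous work-up
Reagents that add atoms: acetic anhydride, CC(=O)OC(C)=O
Why: Chemoselective O-acetylation of the primary allylic alcohol, after which the hindered tertiary carboxylic acid should be recovered unchanged on aqueous work-up.

**Compound list**
1 | pentan-3-one | CCC(=O)CC | starting material
2 | 1-chloro-3-iodopropane | ClCCCI | starting material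
3 | lithium enolate of pentan-3-one (lithium pent-2-en-3-olate) | CC=C(CC)O[Li] | intermediate
4 | 7-chloro-4-methylheptan-3-one (racemic) | CCC(=O)C(C)CCCCl | intermediate
5 | dimethyl malonate (dimethyl propanedioate) | COC(=O)CC(=O)OC | starting material
6 | sodium dimethyl malonate | [Na+].COC(=O)[CH-]C(=O)OC | intermediate
7 | dimethyl 2-(4-methyl-5-oxoheptyl)propanedioate (racemic) | CCC(=O)C(C)CCCC(C(=O)OC)C(=O)OC | intermediate
8 | propynal | C#CC=O | starting material
9 | dimethyl 2-(4-methyl-5-oxoheptyl)-2-[(E)-3-oxoprop-1-enyl]propanedioate (racemic at the methyl-bearing carbon) | CCC(=O)C(C)CCCC(C(=O)OC)(C(=O)OC)/C=C/C=O | intermediate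
10 | dimethyl (2R,3S)-3-methyl-2-(2-oxoethyl)-3-propanoylcyclohexane-1,1-dicarboxylate (propanoyl and oxoethyl groups trans) | CCC(=O)[C@@]1(C)CCCC(C(=O)OC)(C(=O)OC)[C@@H]1CC=O | intermediate
11 | dimethyl (4aS,8aR)-7-hydroxy-4a,6-dimethyl-5-oxooctahydronaphthalene-1,1(2H)-dicarboxylate (trans-fused; C-6/C-7 epimers) | O=C1C(C)C(O)C[C@H]2C(C(=O)OC)(C(=O)OC)CCC[C@]12C | intermediate
12 | dimethyl (4aS,8aR)-4a,6-dimethyl-5-oxo-3,4,4a,5,8,8a-hexahydronaphthalene-1,1(2H)-dicarboxylate (trans-fused: angular CH3 β, ring-fusion H α) | O=C1C(C)=CC[C@H]2C(C(=O)OC)(C(=O)OC)CCC[C@]12C | intermediate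
13 | methyl (4aS,8aS)-4a,6-dimethyl-5-oxo-1,2,3,4,4a,5,8,8a-octahydronaphthalene-1-carboxylate (C-1 epimers; same trans ring fusion as 12) | O=C1C(C)=CC[C@H]2C(C(=O)OC)CCC[C@]12C | intermediate
14 | lithium enolate of the conjugate-reduced ketone (O–Li on C9, C8=C9; otherwise as 13) | [Li]OC1=C(C)CC[C@H]2C(C(=O)OC)CCC[C@]12C | intermediate
15 | methyl (4aS,8aS)-4a,6-dimethyl-5-(trifluoromethanesulfonyloxy)-1,2,3,4,4a,7,8,8a-octahydronaphthalene-1-carboxylate (C-1 epimers) | O=S(=O)(OC1=C(C)CC[C@H]2C(C(=O)OC)CCC[C@]12C)C(F)(F)F | intermediate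
16 | (E)-3-methylpent-2-en-4-yn-1-ol | C#C/C(C)=C/CO | starting material
17 | tert-butyldimethyl{[(E)-3-methylpent-2-en-4-yn-1-yl]oxy}silane | C#C/C(C)=C/CO[Si](C)(C)C(C)(C)C | intermediate
18 | tert-butyldimethyl{[(E)-3-methylpenta-2,4-dien-1-yl]oxy}silane | C=C/C(C)=C/CO[Si](C)(C)C(C)(C)C | intermediate
19 | 9-[(E)-5-(tert-butyldimethylsilyloxy)-3-methylpent-3-enyl]-9-borabicyclo[3.3.1]nonane | CC(C)(C)[Si](C)(C)OC/C=C(\C)CCB1C2CCCC1CCC2 | intermediate
20 | methyl (4aS,8aS)-5-[(E)-5-(tert-butyldimethylsilyloxy)-3-methylpent-3-enyl]-4a,6-dimethyl-1,2,3,4,4a,7,8,8a-octahydronaphthalene-1-carboxylate (C-1 epimers) | CC(C)(C)[Si](C)(C)OC/C=C(\C)CCC1=C(C)CC[C@H]2C(C(=O)OC)CCC[C@]12C | intermediate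
21 | lithium ester enolate of 20 (exocyclic C4=C(OMe)OLi) | CC(C)(C)[Si](C)(C)OC/C=C(\C)CCC1=C(C)CC[C@H]2C(=C(OC)O[Li])CCC[C@]12C | intermediate
22 | methyl (1S,4aS,8aR)-5-[(E)-5-(tert-butyldimethylsilyloxy)-3-methylpent-3-enyl]-1,4a,6-trimethyl-1,2,3,4,4a,7,8,8a-octahydronaphthalene-1-carboxylate (axial ester, equatorial C-1 methyl) | CC(C)(C)[Si](C)(C)OC/C=C(\C)CCC1=C(C)CC[C@H]2[C@@](C)(C(=O)OC)CCC[C@]12C | intermediate
23 | methyl (1S,4aS,8aR)-5-[(E)-5-hydroxy-3-methylpent-3-enyl]-1,4a,6-trimethyl-1,2,3,4,4a,7,8,8a-octahydronaphthalene-1-carboxylate | OC/C=C(\C)CCC1=C(C)CC[C@H]2[C@@](C)(C(=O)OC)CCC[C@]12C | intermediate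
24 | (1S,4aS,8aR)-5-[(E)-5-hydroxy-3-methylpent-3-enyl]-1,4a,6-trimethyl-1,2,3,4,4a,7,8,8a-octahydronaphthalene-1-carboxylic acid | OC/C=C(\C)CCC1=C(C)CC[C@H]2[C@@](C)(C(=O)O)CCC[C@]12C | intermediate
25 | (1S,4aS,8aR)-5-[(E)-5-acetoxy-3-methylpent-3-enyl]-1,4a,6-trimethyl-1,2,3,4,4a,7,8,8a-octahydronaphthalene-1-carboxylic acid (15-acetoxylabda-8,13E-dien-19-oic acid; 4S,5R,10S in labdane numbering) | CC(=O)OC/C=C(\C)CCC1=C(C)CC[C@H]2[C@@](C)(C(=O)O)CCC[C@]12C | target

**Step count**
Total: 13 steps (11 in the main line, 2 for the side-chain fragment). Longest linear sequence: 11 steps (steps 1–6 and 9–13).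

**Steps most likely to fail**

Step 4. Enolisation of the acyclic ketone may be too slow, or the enol addition may proceed with poor enantiofacial or trans/cis selectivity. The fallback sets out from 7 and returns at 12, using known reaction types only. Compound 7 is added to methyl propiolate (Cs2CO3 cat.) to give dimethyl 2-[(E)-3-methoxy-3-oxoprop-1-enyl]-2-(4-methyl-5-oxoheptyl)propanedioate F1. Condensation with enantiopure 1-phenylethylamine (TsOH cat., toluene, reflux with water removal; whichever amine enantiomer the drawn configuration of F4 requires) gives the ketimine F2. On heating, F2 cyclises through its more substituted secondary enamine tautomer, an auxiliary-controlled intramolecular Michael addition known for such chiral imines, to the cyclised ketimine F3. Aqueous acetic acid releases the trans keto triester F4. KOt-Bu in THF closes ring B by Dieckmann-type acylation of C8 by the CH2CO2Me group to give the bicyclic 1,3-diketone F5. O-Triflation at the less hindered C7 oxygen (NaH, PhNTf2) gives the β-triflyloxy enone F6, and formate reduction (Pd(OAc)2, PPh3, HCO2H, Bu3N) removes the triflate to give 12.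

Step 9. Oxidative addition and transmetalation may be slow at the tetrasubstituted triflate next to the quaternary C10, so that β-hydride elimination or protodeboronation of the alkyl partner and hydrolysis of the triflate win. The fallback sets out from 15 and the alkyne 17 and returns at 20. Sonogashira coupling of 15 with 17 (Pd(PPh3)4, CuI, i-Pr2NH) brings a small sp carbon to the hindered position and gives the dienyne F7. Diimide (from 2-nitrobenzenesulfonyl hydrazide and Et3N) then saturates the alkyne and the cis-disubstituted alkene formed from it, but should spare the trisubstituted and tetrasubstituted alkenes, giving 20.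

Step 3. Base-induced oligomerisation of propynal may outrun addition of the hindered tertiary malonate anion, or E/Z equilibration may stay incomplete. The fallback sets out from 7 and returns at 9. Michael addition of 7 to acrolein (NaOMe cat., MeOH) gives dimethyl 2-(4-methyl-5-oxoheptyl)-2-(3-oxopropyl)propanedioate F8. Amine-catalysed α-selenenylation of the aldehyde (N-(phenylseleno)phthalimide, pyrrolidine cat.), which should leave the hindered ketone untouched, gives the α-phenylseleno aldehyde F9. NaIO4 oxidation and syn-elimination of the selenoxide give the (E)-enal 9.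

**Further compounds**
F1 | step 4 | dimethyl 2-[(E)-3-methoxy-3-oxoprop-1-enyl]-2-(4-methyl-5-oxoheptyl)propanedioate | CCC(=O)C(C)CCCC(C(=O)OC)(C(=O)OC)/C=C/C(=O)OC
F2 | step 4 | ketimine of F1 with 1-phenylethylamine (configuration of the amine not encoded in the SMILES of F2 and F3) | CCC(=NC(C)c1ccccc1)C(C)CCCC(C(=O)OC)(C(=O)OC)/C=C/C(=O)OC
F3 | step 4 | cyclised ketimine (ring A closed, trans) | CCC(=NC(C)c1ccccc1)[C@@]1(C)CCCC(C(=O)OC)(C(=O)OC)[C@@H]1CC(=O)OC
F4 | step 4 | dimethyl (2R,3S)-2-(2-methoxy-2-oxoethyl)-3-methyl-3-propanoylcyclohexane-1,1-dicarboxylate | CCC(=O)[C@@]1(C)CCCC(C(=O)OC)(C(=O)OC)[C@@H]1CC(=O)OC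
F5 | step 4 | dimethyl (4aS,8aR)-4a,6-dimethyl-5,7-dioxooctahydronaphthalene-1,1(2H)-dicarboxylate | O=C1C(C)C(=O)C[C@H]2C(C(=O)OC)(C(=O)OC)CCC[C@]12C
F6 | step 4 | dimethyl (4aS,8aR)-4a,6-dimethyl-5-oxo-7-(trifluoromethanesulfonyloxy)-3,4,4a,5,8,8a-hexahydronaphthalene-1,1(2H)-dicarboxylate | O=C1C(C)=C(OS(=O)(=O)C(F)(F)F)C[C@H]2C(C(=O)OC)(C(=O)OC)CCC[C@]12C
F7 | step 9 | methyl (4aS,8aS)-5-[(E)-5-(tert-butyldimethylsilyloxy)-3-methylpent-3-en-1-ynyl]-4a,6-dimethyl-1,2,3,4,4a,7,8,8a-octahydronaphthalene-1-carboxylate (C-1 epimers) | CC(C)(C)[Si](C)(C)OC/C=C(\C)C#CC1=C(C)CC[C@H]2C(C(=O)OC)CCC[C@]12C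
F8 | step 3 | dimethyl 2-(4-methyl-5-oxoheptyl)-2-(3-oxopropyl)propanedioate | CCC(=O)C(C)CCCC(C(=O)OC)(C(=O)OC)CCC=O
F9 | step 3 | dimethyl 2-(4-methyl-5-oxoheptyl)-2-[3-oxo-2-(phenylselanyl)propyl]propanedioate | CCC(=O)C(C)CCCC(C(=O)OC)(C(=O)OC)CC([Se]c1ccccc1)C=O
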